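## Retrosynthetic overview
1. There is only one ring, the 31-membered lactone. It is formed last by closing the acyl C–O bond (Yamaguchi) of 30-hydroxytriacontanoic acid.
2. The plain C30 chain is traced back to its 17-oxo derivative (Wolff–Kishner), then to the 15-en-17-one, then to the 15-hydroxy-17-ketone, which is an aldol retron.
3. The key C15–C16 bond comes from an intermolecular directed aldol. The kinetic lithium enolate of 15-silyloxypentadecan-2-one (C15) adds to methyl 15-oxopentadecanoate (C15).
4. The ketone half comes from ethyl acetoacetate (3 C kept) and 12-bromododecan-1-ol, itself made from dodecane-1,12-diol. The aldehyde half comes from ω-pentadecalactone by methanolysis and oxidation.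

Assumption: the SMILES is read as one C=O, 29 CH2 and one ring O (31-membered ring, C30H58O2); it has no stereocentre and no C=C, so the target is achiral and no enantiocontrol is needed.

## Route

Step 1
Reactants: 1 dodecane-1,12-diol
Product: 2 12-bromododecan-1-ol
Conditions: 48% aq HBr (1.2 equiv), toluene, reflux, 24 h
Reagents that add atoms: hydrogen bromide, Br
Why: SN2 displacement of the protonated hydroxyl by bromide, in which the bromo alcohol passes into the toluene layer and is shielded from a second substitution, so the monobromide dominates and no stereocentre is made.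

Step 2
Reactants: 3 ethyl acetoacetate; 2 12-bromododecan-1-ol
Product: 5 ethyl 2-acetyl-14-hydroxytetradecanoate (racemic), via ethyl acetoacetate sodium enolate 4 (not isolated)
Conditions: 3 (1.5 equiv), NaOEt (1.4 equiv), EtOH, rt, 30 min; then 2 (1.0 equiv), NaI (10 mol %), reflux, 16 h
Reagents that add atoms: sodium ethoxide, CC[O-].[Na+] (supplies only the Na of intermediate 4)
Why: Acetoacetic ester alkylation (SN2, iodide-catalysed), in which all ethoxide is consumed by the more acidic β-keto ester (pKa about 11 against about 16 for the alcohol), so the enolate carbon attacks the primary halide while the free OH is a spectator; the new C2 centre is racemic and is erased in step 3.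

Step 3
Reactants: 5 ethyl 2-acetyl-14-hydroxytetradecanoate
Product: 7 15-hydroxypentadecan-2-one, via 2-acetyl-14-hydroxytetradecanoic acid 6 (not isolated)
Conditions: 5% aq NaOH, EtOH, rt, 12 h; then 20% H2SO4 to pH 1, 80 °C, 2 h
Reagents that add atoms: sodium hydroxide, [Na+].[OH-] (its O enters intermediate 6 only and leaves in CO2)
Why: Ketonic cleavage of the acetoacetic ester synthesis, in which dilute hydroxide saponifies the ester without retro-Claisen cleavage and the free β-keto acid loses CO2 through a cyclic six-membered transition state on warming, which also removes the racemic centre.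

Step 4
Reactants: 7 15-hydroxypentadecan-2-one
Product: 8 15-[(tert-butyldimethylsilyl)oxy]pentadecan-2-one
Conditions: TBSCl (1.2 equiv), imidazole (2.5 equiv), DMF, rt, 4 h
Reagents that add atoms: tert-butyldimethylsilyl chloride, CC(C)(C)[Si](C)(C)Cl
Why: Imidazole-promoted silyl ether protection of the unhindered primary alcohol removes the only O–H proton that would consume LDA in step 7, and the ketone is untouched.

Step 5
Reactants: 9 ω-pentadecalactone (oxacyclohexadecan-2-one)
Product: 10 methyl 15-hydroxypentadecanoate
Conditions: MeOH (solvent), H2SO4 (5 mol %), reflux, 12 h; NaHCO3 before evaporation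
Reagents that add atoms: methanol, CO
Why: Acid-catalysed transesterification (ring-opening methanolysis) is pushed fully to the open hydroxy ester by methanol as solvent, and neutralisation before evaporation prevents re-closure or oligomerisation.

Step 6
Reactants: 10 methyl 15-hydroxypentadecanoate
Product: 11 methyl 15-oxopentadecanoate
Conditions: TEMPO (10 mol %), PhI(OAc)2 (1.1 equiv), CH2Cl2, rt, 3 h; use fresh
Reagents that add atoms: none
Why: TEMPO/PhI(OAc)2 oxoammonium oxidation of a primary alcohol stops at the aldehyde in water-free CH2Cl2 and does not touch the ester.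

Step 7 (key step)
Reactants: 8 15-[(tert-butyldimethylsilyl)oxy]pentadecan-2-one; 11 methyl 15-oxopentadecanoate
Product: 13 methyl 30-[(tert-butyldimethylsilyl)oxy]-15-hydroxy-17-oxotriacontanoate (racemic), via lithium 15-[(tert-butyldimethylsilyl)oxy]pentadec-1-en-2-olate 12 (not isolated)
Conditions: i-Pr2NH, n-BuLi, THF, −78 to 0 °C (LDA, 1.05 equiv per 8); 8 (1.1 equiv) added slowly, −78 °C, 45 min; 11 (1.0 equiv) in THF, −78 °C, 45 min; AcOH/THF quench at −78 °C
Reagents that add atoms: n-butyllithium, [Li]CCCC (supplies, through LDA, only the Li of intermediate 12)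
Why: Directed crossed aldol addition, in which LDA at −78 °C irreversibly removes the less hindered methyl proton of the 2-alkanone (kinetic enolate) and this preformed enolate adds to the aldehyde far faster than it attacks the methyl ester or exchanges protons, forming the C15–C16 bond; the C15 carbinol centre arises racemic and is destroyed in step 8.

Step 8
Reactants: 13 methyl 30-[(tert-butyldimethylsilyl)oxy]-15-hydroxy-17-oxotriacontanoate
Product: 15 methyl (15E)-30-[(tert-butyldimethylsilyl)oxy]-17-oxotriacont-15-enoate, via β-mesyloxy ketone 14 (not isolated)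
Conditions: MsCl (1.5 equiv), Et3N (3 equiv), CH2Cl2, 0 °C, 30 min; then DBU (2 equiv), rt, 2 h
Reagents that add atoms: methanesulfonyl chloride, CS(=O)(=O)Cl (its atoms sit only in intermediate 14)
Why: Mesylation followed by base-induced E1cB elimination of the β-mesyloxy ketone gives the conjugated (E)-enone as the thermodynamic product, and the geometry is of no consequence because the alkene is hydrogenated next.

Step 9
Reactants: 15 methyl (15E)-30-[(tert-butyldimethylsilyl)oxy]-17-oxotriacont-15-enoate
Product: 16 methyl 30-[(tert-butyldimethylsilyl)oxy]-17-oxotriacontanoate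
Conditions: H2 (1 atm), 10% Pd/C, EtOAc, rt, 6 h
Reagents that add atoms: none
Why: Heterogeneous catalytic hydrogenation saturates the conjugated C=C chemoselectively, since dialkyl ketones, esters and TBS ethers are inert to Pd/C and 1 atm H2 in ethyl acetate.

Step 10
Reactants: 16 methyl 30-[(tert-butyldimethylsilyl)oxy]-17-oxotriacontanoate
Product: 17 methyl 30-hydroxy-17-oxotriacontanoate
Conditions: p-TsOH·H2O (10 mol %), MeOH/THF 1:1, 40 °C, 3 h; aqueous work-up, crystallisation
Reagents that add atoms: none
Why: Acid-catalysed methanolysis (desilylation) of the unhindered primary TBS ether is fast, the methyl ester can only exchange degenerately with methanol, and any dimethyl ketal reverts on aqueous work-up.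

Step 11
Reactants: 17 methyl 30-hydroxy-17-oxotriacontanoate
Product: 20 30-hydroxytriacontanoic acid, via potassium 30-hydroxy-17-oxotriacontanoate 18 (not isolated), via potassium 17-hydrazinylidene-30-hydroxytriacontanoate 19 (not isolated)
Conditions: KOH (6 equiv), diethylene glycol, 110 °C, 1 h; N2H4·H2O (8 equiv), 135 °C, 3 h; distil to 200 °C, 5 h; cool, 3 M HCl; recrystallise
Reagents that add atoms: potassium hydroxide, [K+].[OH-] (O of the carboxyl group, K of 18 and 19); hydrazine hydrate, NN.O (N only in intermediate 19)
Why: Saponification comes first so that hydrazine meets a carboxylate and cannot form an acyl hydrazide, then the Wolff–Kishner reduction (Huang-Minlon form) expels N2 from the hydrazone under hot KOH to leave CH2, a classic high-yielding operation on long-chain keto acids in which carboxylate and alkoxide are spectators.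

Step 12
Reactants: 20 30-hydroxytriacontanoic acid
Product: 22 oxacyclohentriacontan-2-one (30-triacontanolide), via mixed 2,4,6-trichlorobenzoic anhydride 21 (not isolated)
Conditions: 2,4,6-Cl3C6H2COCl (1.3 equiv), Et3N (1.5 equiv), THF, 45 °C, 2 h; then syringe pump (12 h) into DMAP (6 equiv), toluene, reflux, final 1 mM
Reagents that add atoms: 2,4,6-trichlorobenzoyl chloride, O=C(Cl)c1c(Cl)cc(Cl)cc1Cl (its atoms sit only in intermediate 21)
Why: Yamaguchi macrolactonisation, in which the carboxylate is selectively turned into the hindered mixed anhydride, DMAP transfers the aliphatic acyl group, and slow addition into hot dilute toluene keeps closure of the strain-free 31-membered ring ahead of oligomerisation; no stereocentre is involved.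

## Compound list
1 | dodecane-1,12-diol | OCCCCCCCCCCCCO | starting material
2 | 12-bromododecan-1-ol | OCCCCCCCCCCCCBr | intermediate
3 | ethyl acetoacetate | CCOC(=O)CC(C)=O | starting material
4 | ethyl acetoacetate sodium enolate (not isolated) | CCOC(=O)C=C(C)[O-].[Na+] | intermediate
5 | ethyl 2-acetyl-14-hydroxytetradecanoate (racemic) | CCOC(=O)C(CCCCCCCCCCCCO)C(C)=O | intermediate
6 | 2-acetyl-14-hydroxytetradecanoic acid (racemic, not isolated) | OC(=O)C(CCCCCCCCCCCCO)C(C)=O | intermediate
7 | 15-hydroxypentadecan-2-one | CC(=O)CCCCCCCCCCCCCO | intermediate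
8 | 15-[(tert-butyldimethylsilyl)oxy]pentadecan-2-one | CC(=O)CCCCCCCCCCCCCO[Si](C)(C)C(C)(C)C | intermediate
9 | ω-pentadecalactone (oxacyclohexadecan-2-one) | O=C1CCCCCCCCCCCCCCO1 | starting material
10 | methyl 15-hydroxypentadecanoate | COC(=O)CCCCCCCCCCCCCCO | intermediate
11 | methyl 15-oxopentadecanoate | COC(=O)CCCCCCCCCCCCCC=O | intermediate
12 | lithium 15-[(tert-butyldimethylsilyl)oxy]pentadec-1-en-2-olate (not isolated) | [Li+].[O-]C(=C)CCCCCCCCCCCCCO[Si](C)(C)C(C)(C)C | intermediate
13 | methyl 30-[(tert-butyldimethylsilyl)oxy]-15-hydroxy-17-oxotriacontanoate (racemic) | COC(=O)CCCCCCCCCCCCCC(O)CC(=O)CCCCCCCCCCCCCO[Si](C)(C)C(C)(C)C | intermediate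
14 | methyl 30-[(tert-butyldimethylsilyl)oxy]-15-(methanesulfonyloxy)-17-oxotriacontanoate (racemic, not isolated) | COC(=O)CCCCCCCCCCCCCC(OS(C)(=O)=O)CC(=O)CCCCCCCCCCCCCO[Si](C)(C)C(C)(C)C | intermediate
15 | methyl (15E)-30-[(tert-butyldimethylsilyl)oxy]-17-oxotriacont-15-enoate | COC(=O)CCCCCCCCCCCCC/C=C/C(=O)CCCCCCCCCCCCCO[Si](C)(C)C(C)(C)C | intermediate
16 | methyl 30-[(tert-butyldimethylsilyl)oxy]-17-oxotriacontanoate | COC(=O)CCCCCCCCCCCCCCCC(=O)CCCCCCCCCCCCCO[Si](C)(C)C(C)(C)C | intermediate
17 | methyl 30-hydroxy-17-oxotriacontanoate | COC(=O)CCCCCCCCCCCCCCCC(=O)CCCCCCCCCCCCCO | intermediate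
18 | potassium 30-hydroxy-17-oxotriacontanoate (not isolated) | [K+].[O-]C(=O)CCCCCCCCCCCCCCCC(=O)CCCCCCCCCCCCCO | intermediate
19 | potassium 17-hydrazinylidene-30-hydroxytriacontanoate (not isolated) | [K+].[O-]C(=O)CCCCCCCCCCCCCCCC(=NN)CCCCCCCCCCCCCO | intermediate
20 | 30-hydroxytriacontanoic acid | OC(=O)CCCCCCCCCCCCCCCCCCCCCCCCCCCCCO | intermediate
21 | 30-hydroxytriacontanoic 2,4,6-trichlorobenzoic anhydride (not isolated) | OCCCCCCCCCCCCCCCCCCCCCCCCCCCCCC(=O)OC(=O)c1c(Cl)cc(Cl)cc1Cl | intermediate
22 | oxacyclohentriacontan-2-one (30-triacontanolide, achiral) | O=C1CCCCCCCCCCCCCCCCCCCCCCCCCCCCCO1 | target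

## Counts and risks
- Total step count: 12.
- Longest linear sequence: 10 (steps 1, 2, 3, 4, 7, 8, 9, 10, 11, 12). The aldehyde branch (steps 5 and 6) joins at step 7.

**Risk 1, step 7 (aldol).**
- The waxy partners may come out of THF at −78 °C. The enolisable aldehyde can be deprotonated by the basic enolate, and the aldolate can revert.
- The fallback sets out from 8 and comes back at 13. It replaces the basic metal enolate by an isolated neutral nucleophile and Lewis-acid activation of the electrophile (Mukaiyama aldol).
- Compound 8 is treated with LDA in the presence of TMSCl (THF, −78 °C). The product is distilled or filtered through deactivated silica to give 15-[(tert-butyldimethylsilyl)oxy]-2-[(trimethylsilyl)oxy]pentadec-1-ene F1.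
- F1 is then combined with 11 and BF3·OEt2 in CH2Cl2 at −78 °C, a better solvent for these lipids. Aqueous work-up gives 13.

**Risk 2, step 12 (macrolactonisation).**
- The seco acid is poorly soluble, and diolide or oligomer formation competes.
- The fallback sets out from 20 and comes back at 22. It closes the alkyl C–O bond by SN2 instead of the acyl C–O bond.
- Compound 20 is heated with 33% HBr in AcOH and a little H2SO4 to give 30-bromotriacontanoic acid F4.
- F4 is added slowly to Cs2CO3 in DMF at 80 °C (about 2 mM). The naked caesium carboxylate displaces the terminal bromide intramolecularly (Kruizinga–Kellogg cyclisation) and gives 22.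

**Risk 3, step 11 (Wolff–Kishner).**
- The C30 soap foams and dissolves poorly at 200 °C, which can lead to incomplete reduction or azine formation.
- The fallback sets out from 17 and comes back at 20. It removes the carbonyl reductively through sulfur under near-neutral conditions (Mozingo reduction).
- Compound 17 with ethane-1,2-dithiol and BF3·OEt2 in CH2Cl2 gives methyl 16-[2-(13-hydroxytridecyl)-1,3-dithiolan-2-yl]hexadecanoate F2.
- Raney nickel in refluxing EtOH/THF desulfurises F2 to methyl 30-hydroxytriacontanoate F3.
- LiOH in THF/MeOH/H2O at 50 °C, followed by HCl, then gives 20.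

## Further compounds
F1 | step 7 | 15-[(tert-butyldimethylsilyl)oxy]-2-[(trimethylsilyl)oxy]pentadec-1-ene | C=C(CCCCCCCCCCCCCO[Si](C)(C)C(C)(C)C)O[Si](C)(C)C
F2 | step 11 | methyl 16-[2-(13-hydroxytridecyl)-1,3-dithiolan-2-yl]hexadecanoate | COC(=O)CCCCCCCCCCCCCCCC1(CCCCCCCCCCCCCO)SCCS1
F3 | step 11 | methyl 30-hydroxytriacontanoate | COC(=O)CCCCCCCCCCCCCCCCCCCCCCCCCCCCCO
F4 | step 12 | 30-bromotriacontanoic acid | OC(=O)CCCCCCCCCCCCCCCCCCCCCCCCCCCCCBr
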